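(The numbers of this flask were drawn at random within sensible limits; what happens was integrated by code.)

Colleague, here is the quick number you asked for, and my answer to your hunch that more free base pushes the electrophile further along.

the same everywhere: electrophile 12 mM; gas 1.3 mM (held); time 2.0 d
- amber: free base 3.00 equiv
- blue: free base 4.50 equiv
- green: free base 6.80 equiv

    electrophile + nucleophile → acid set free + target (k1 = 12.2 L mol⁻¹ h⁻¹)
    nucleophile + acid set free ⇌ protonated nucleophile, settled at all times (K2 = 6.8 × 10⁵ L mol⁻¹)
    acid set free + free base ⇌ salt of the base, settled at all times (K3 = 1.16 × 10⁶ L mol⁻¹)
    gas ⇌ nucleophile, rate k4*(csat - [nucleophile]) (k4 = 0.277 h⁻¹, csat = 1.3 mM)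
    target → over-reaction product (k5 = 0.0777 h⁻¹)
    target ⇌ isomer of the product (K6 = 0.56, k6 = 0.0171 h⁻¹)

- at the start none of nucleophile is dissolved
- run time (amber): 2.0 d

- part of the electrophile that has reacted at the end, amber
- part of the electrophile that has reacted at the end, blue
- part of the electrophile that has reacted at the end, green
- what raising the equivalents of free base from its lowest to its highest value here does to the part of the electrophile that has reacted (changes below 5 percentage points count as none) (no change / it rises / it falls)

Dissolved nucleophile enters from the held gas and leaves by reaction with the electrophile. Entry falls as [nucleophile] rises, while the drain goes with [nucleophile] and [electrophile], so I hold [electrophile] at its charge and set the two rates equal, and time drops out of the balance. I call 0.529 the drain ratio, the rate constant of the coupling times the electrophile charge over the transfer coefficient. The transfer relaxes in 3.61 h, shorter than the 2.0 d run, so [nucleophile] soon sits near csat divided by one plus the ratio, 0.850 mM. Holding that value, I let the electrophile decay pseudo-first-order at 0.0104 h⁻¹, a half-life of 2.78 d. The part reacted comes to 39.2% in amber, 39.2% in blue and 39.2% in green, since the free base stands nowhere in the ratio.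

I doubt your hunch. The free base reaches the electrophile through the acid, and even in amber, its lowest charge, it outbids saturated nucleophile for acid 47.2 times over. So I reckon protonated nucleophile ties up about 0.83 percentage points of the electrophile charge in amber, less than the 5 points that counts as a change, and I commit to no change.

The forecast, made apart from me, gives 39.6%, 39.7% and 39.8% for amber, blue and green, and no change: “Base loading shifts this by only about 0.1 point, so there is no meaningful change.” Its amber figure lies a little above mine.

The simulation gives 39.7%, 39.7% and 39.7%, so no change, with 0.093 points between lowest and highest base. Green's number moves by 5 points once the reading shifts to 1.72 d or 2.30 d. In the neighbour of amber charged with 20 mM, the drain ratio rises to 0.881, which gives 33.3% reacted against 34.3% in that flask. In amber, the electrophile's half-life from the ratio, 2.78 d, is longer than that of target by its passing into over-reaction product, 0.37 d. At 2.00 d amber holds 9.03% of the electrophile charged as target and 27.1% as over-reaction product.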